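The constants used here belong to no real substance; the result is computed.

In a one-step world Q turns into G and a flask asks for time; here Q has a second way out and J has a slow trap.

| flask | Q | J | time | remark | temperature |
|---|---|---|---|---|---|
| north-west | 0.10 M | 9.0 mM | 20 min | at 70 °C until 6.0 min, from then on at 110 °C |  |
| east | 0.10 M | 9.0 mM | 20 min |  | 110 °C |
| west | 0.10 M | 9.0 mM | 20 min |  | 70 °C |
| south-west | 0.10 M | 9.0 mM | 20 min |  | 90 °C |

    Q + J → J + G (k1 = 0.17 /M/s, Ea1 = 45.0 kJ/mol)
    Q → D (k2 = 0.0014 /s, Ea2 = 107 kJ/mol)
    Q + J → Q.J (k3 = 0.0061 /M/s, Ea3 = 62.0 kJ/mol)
    (constants at 90 °C)

* the best flask by share of G in all that became G or D; "all alike" if 1.5 percentage points covers them all (north-west / east / west / south-west / all alike)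
* share of G in all that became G or D, north-west
* share of G in all that became G or D, east
* share of G in all that became G or D, west
* share of G in all that became G or D, south-west

- the constants hold at 90 °C; other temperatures follow from the activation energies

I began by comparing the two ways out. Q goes to G at the G step's constant times [Q][J], and to D at the D step's constant times [Q], so [Q] cancels in their ratio. The two routes run equally fast at the break-even [J], the D constant over the G constant, 8.24 mM at 90 °C. The share of G, the selectivity, is then [J]/([J] + break-even). For south-west, the charged 9.0 mM gave a first answer of 52.2%.

Something looked wrong when I followed J. The trap's constant lies 27.9 times below the G step's, and the G step hands J back, yet my first answer, applied to the charged Q, implied that south-west loses 20.8% of its J. It clears up by counting rounds. The trap takes 0.0359 of a J for each G made, and that first answer, applied to the charged Q, means 5.80 G for each J charged, so small losses add up to 1.87 mM.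

So I went round once more. J falls in step with G made, so the average G met the midpoint, 8.06 mM, and south-west's share became 49.5%. Heat moves the break-even: it is 2.49 mM for west and 24.1 mM for east. First answers of 78.3% for west and 27.2% for east put west highest. I did not reckon north-west, which has both temperatures.

The forecast said west, with 38.4% for north-west, 25.8% for east, 77.1% for west and 49.7% for south-west, since “heat favours D and the coolest flask gives the best share of G”.

The simulation gave west, with 38.4%, 25.8%, 77.1% and 49.7% in the same order. South-west held 18.7% of its catalyst as Q.J at 20.0 min. The break-even over my midpoint [J] gives D over G in south-west as 1.02, and that flask stood at D 47.7% and G 47.0%.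

The neighbour of east charged with 2.30 mM of J sits far below its break-even of 24.1 mM. The first answer is 8.73%; the trap's toll at that temperature, 0.0481, brings the midpoint to 2.09 mM and the share to 7.98%. The simulation gave 8.03%.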